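**Retrosynthetic overview**
1. The target comes from benzoate opening (C7–O bond) of a C1–O–C7 spiro-oxirane. Before that come O3-benzoylation and an anti-SE2' oxidation of a C3=C4/C5–Si allylsilane, which installs C3–O and moves the alkene to C4=C5.
2. The spiro-oxirane comes from reduction and inverting ring closure of a C1 bromo aldehyde. That aldehyde is the product of a catalytic enantioselective Diels–Alder reaction forming C1–C2 and C5–C6, between a (1E,3E)-1-acetoxy-4-silylbutadiene (C2–C5) and (Z)-3-benzoyloxy-2-bromoacrolein (C6, C1, C7).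
3. Enabling feature: in the cyclohexene ring, C2(OAc)–C3(O)–C4=C5 is one allylic transposition away from C2(OAc)–C3=C4–C5(Si), which is a Diels–Alder cyclohexene. C1 (bearing O and C7) and C6 (bearing O, trans to O1) are the α- and β-carbons of a trisubstituted enal. A bromine on C1 lets the endo adduct be corrected by inversion.
4. Ring order: cyclohexene (step 5), temporary C1–O–C7 oxirane (step 6, opened in step 9), temporary C3–C4 oxirane (step 7, opened in the flask).
5. Building blocks: the diene in three steps from but-3-yn-1-ol, and the dienophile in one step from 2-bromomalonaldehyde. The C2 acetate and the C6 benzoate are carried in by the two partners.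

Key step: step 5

Numbering in the text: C1 is the tertiary carbinol carbon bearing C7, C2 is CHOAc, C3 is CHOBz, C4=C5 is the alkene and C6 is CHOBz. The "top face" is the face of C1–OH and C2–OAc in the target.

Assumption: the sense of induction in step 5 is taken from the accepted enal-binding model of N-protonated oxazaborolidines (B–O coordination, formyl C–H···O contact, s-trans enal, one face covered by a gem-phenyl group). On this model the (R)-catalyst opens the Si face of C1, and the equally available (S)-catalyst would give the mirror image.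

**Step 1**
Reactants: 1 but-3-yn-1-ol
Product: 2 (E)-4-[dimethyl(phenyl)silyl]but-3-en-1-ol
Conditions: PhMe2SiH, PtCl2 (1 mol %), XPhos (2 mol %), THF, 50 °C
Reagents that add atoms: dimethyl(phenyl)silane C[SiH](C)c1ccccc1
Why: Platinum-catalysed hydrosilylation (syn addition, Chalk–Harrod type) of a terminal alkyne puts silicon on the terminal carbon and should give the β-(E)-vinylsilane, with the bulky phosphine suppressing the α-isomer and O-silylation.

**Step 2**
Reactants: 2 (E)-4-[dimethyl(phenyl)silyl]but-3-en-1-ol
Product: 3 (E)-4-[dimethyl(phenyl)silyl]but-3-enal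
Conditions: Dess–Martin periodinane, CH2Cl2, 0 °C → rt
Reagents that add atoms: none
Why: Dess–Martin oxidation takes the primary alcohol to the aldehyde without base, and any drift of the double bond into conjugation is harmless because both aldehydes give the same extended enolate in step 3.

**Step 3**
Reactants: 3 (E)-4-[dimethyl(phenyl)silyl]but-3-enal
Product: 4 (1E,3E)-4-[dimethyl(phenyl)silyl]buta-1,3-dien-1-yl acetate
Conditions: Ac2O, Et3N, DMAP (10 mol %), CH2Cl2, rt; chromatography on Et3N-washed silica
Reagents that add atoms: acetic anhydride CC(=O)OC(C)=O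
Why: In this enol acetylation (O-acylation of the extended enolate) the doubly activated α-hydrogen is removed by Et3N, the vinylsilane geometry is kept, the new enol double bond should form mainly E on steric grounds, and the 1Z isomer is separated (it could not reach the s-cis form needed in step 5 anyway).

**Step 4**
Reactants: 5 2-bromomalonaldehyde
Product: 6 (Z)-2-bromo-3-oxoprop-1-en-1-yl benzoate
Conditions: BzCl, Et3N, CH2Cl2, −20 → 0 °C
Reagents that add atoms: benzoyl chloride O=C(Cl)c1ccccc1
Why: O-acylation of the extended enolate of the 1,3-dialdehyde should place the benzoyloxy group trans to CHO and cis to Br (Z), the geometry general for β-substituted 2-bromoenals, since reversible addition–elimination lets the isomers settle to the less crowded, dipole-minimised form.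

**Step 5**
Reactants: 4 (1E,3E)-4-[dimethyl(phenyl)silyl]buta-1,3-dien-1-yl acetate; 6 (Z)-2-bromo-3-oxoprop-1-en-1-yl benzoate
Product: 7 (1R,2S,5R,6S)-2-acetoxy-6-benzoyloxy-1-bromo-5-[dimethyl(phenyl)silyl]cyclohex-3-ene-1-carbaldehyde
Conditions: (R)-3,3-diphenyl-1-(o-tolyl)pyrrolo-oxazaborolidine (20 mol %), Tf2NH (18 mol %), 4 (1.5 equiv), CH2Cl2, −78 → −40 °C
Reagents that add atoms: none
Why: The N-protonated oxazaborolidine binds the formyl oxygen of 6 at boron (with a supporting formyl C–H···O contact), lowers the enal LUMO and triggers a concerted but asynchronous normal-demand [4π+2π] cycloaddition in which C5–C6 (to the enal β-carbon) leads and C1–C2 follows; the closest known reaction type is the oxazaborolidinium-catalysed enantioselective Diels–Alder reaction of 2-bromoacrolein and its β-substituted congeners with acyclic dienes. The one ring closed is the cyclohexene C1–C6, by intermolecular suprafacial/suprafacial [4+2] closure. Regiochemistry is the "ortho" mode: the acetoxy donor on C2 places the largest HOMO coefficient on the silyl-bearing terminus C5, which pairs with the electrophilic β-carbon C6, so that C2 bonds to the bromine-bearing C1. C2 and C5 are set cis by the E,E geometry of 4, C1 and C6 (Br cis to OBz) by the Z geometry of 6, and the two pairs are related by the Alder endo orientation of the catalyst-bound formyl group, reinforced because the exo mode would press the C6 benzoate against the C5 silyl group; hence CHO, OAc and Si share the top face and Br and OBz the bottom face. Absolute configuration comes from the catalyst alone: in the bound s-trans enal a gem-phenyl group of the (R)-catalyst covers the Re face of C1, the diene adds to the Si face, and all four stereocentres follow from that one choice. The step needs endo over exo, one enal face, and activation of the aldehyde rather than of the ester carbonyls or the allylic acetate of the product, which the higher Lewis basicity of the formyl oxygen, a slight excess of oxazaborolidine over Tf2NH (no free acid) and the low temperature should secure.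

**Step 6**
Reactants: 7 (1R,2S,5R,6S)-2-acetoxy-6-benzoyloxy-1-bromo-5-[dimethyl(phenyl)silyl]cyclohex-3-ene-1-carbaldehyde
Product: 9 (3S,4S,7R,8R)-4-acetoxy-8-benzoyloxy-7-[dimethyl(phenyl)silyl]-1-oxaspiro[2.5]oct-5-ene, via bromohydrin 8 (not isolated)
Conditions: NaBH4, THF–MeOH, −20 °C; aqueous work-up; crude 8, DBU, CH2Cl2, 0 °C → rt
Reagents that add atoms: none
Why: Chemoselective borohydride reduction of the aldehyde (esters untouched) is followed by halohydrin ring closure (intramolecular Williamson reaction, 3-exo-tet), in which O7 displaces the tertiary bromide from the rear, so C1 is inverted, its oxygen arrives on the top face beside C2–OAc and C7 swings to the face of C6–OBz.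

**Step 7**
Reactants: 9 (3S,4S,7R,8R)-4-acetoxy-8-benzoyloxy-7-[dimethyl(phenyl)silyl]-1-oxaspiro[2.5]oct-5-ene
Product: 11 (3R,4S,7R,8S)-8-acetoxy-4-benzoyloxy-7-hydroxy-1-oxaspiro[2.5]oct-5-ene, via epoxysilane 10 (not isolated)
Conditions: mCPBA, CH2Cl2, 0 °C → rt; then PPTS (10 mol %), THF–H2O, rt
Reagents that add atoms: mCPBA O=C(OO)c1cccc(Cl)c1
Why: Prilezhaev epoxidation of the allylsilane should occur anti to the C5–Si bond (also the face away from C2–OAc and the oxirane oxygen), and the acid-triggered anti elimination of silicon with the C4–O bond (Peterson-type, overall anti-SE2') moves the alkene to C4=C5 and leaves C3–OH trans to C2–OAc.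

**Step 8**
Reactants: 11 (3R,4S,7R,8S)-8-acetoxy-4-benzoyloxy-7-hydroxy-1-oxaspiro[2.5]oct-5-ene
Product: 12 (3R,4S,7R,8S)-8-acetoxy-4,7-bis(benzoyloxy)-1-oxaspiro[2.5]oct-5-ene
Conditions: BzCl, pyridine, DMAP (5 mol %), CH2Cl2, 0 °C
Reagents that add atoms: benzoyl chloride O=C(Cl)c1ccccc1
Why: DMAP-catalysed acylation of the only free hydroxyl group touches no stereocentre, and the cold, brief reaction leaves the neighbouring acetate in place.

**Step 9**
Reactants: 12 (3R,4S,7R,8S)-8-acetoxy-4,7-bis(benzoyloxy)-1-oxaspiro[2.5]oct-5-ene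
Product: 13 (1R,2S,3R,6S)-2-acetoxy-3,6-bis(benzoyloxy)-1-[(benzoyloxy)methyl]cyclohex-4-en-1-ol
Conditions: BzOH (3 equiv), n-Bu4N benzoate (20 mol %), MeCN, 70 °C
Reagents that add atoms: benzoic acid O=C(O)c1ccccc1
Why: Carboxylate opening of a 2,2-disubstituted oxirane is an SN2 attack at the unsubstituted carbon C7, so the C1–O bond and the configuration at C1 are kept, and the excess acid protonates the tertiary alkoxide before acyl groups can migrate.

**Compound list**
1 | but-3-yn-1-ol | C#CCCO | starting material
2 | (E)-4-[dimethyl(phenyl)silyl]but-3-en-1-ol | OCC/C=C/[Si](C)(C)c1ccccc1 | intermediate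
3 | (E)-4-[dimethyl(phenyl)silyl]but-3-enal | O=CC/C=C/[Si](C)(C)c1ccccc1 | intermediate
4 | (1E,3E)-4-[dimethyl(phenyl)silyl]buta-1,3-dien-1-yl acetate | CC(=O)O/C=C/C=C/[Si](C)(C)c1ccccc1 | intermediate
5 | 2-bromomalonaldehyde | O=CC(Br)C=O | starting material
6 | (Z)-2-bromo-3-oxoprop-1-en-1-yl benzoate (OBz cis to Br, trans to CHO) | O=C/C(Br)=C/OC(=O)c1ccccc1 | intermediate
7 | (1R,2S,5R,6S)-2-acetoxy-6-benzoyloxy-1-bromo-5-[dimethyl(phenyl)silyl]cyclohex-3-ene-1-carbaldehyde (CHO, OAc, Si on the top face; Br, OBz on the bottom face) | CC(=O)O[C@H]1C=C[C@@H]([Si](C)(C)c2ccccc2)[C@H](OC(=O)c3ccccc3)[C@@]1(Br)C=O | intermediate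
8 | bromohydrin, [(1R,2S,5R,6S)-2-acetoxy-6-benzoyloxy-1-bromo-5-[dimethyl(phenyl)silyl]cyclohex-3-en-1-yl]methanol | CC(=O)O[C@H]1C=C[C@@H]([Si](C)(C)c2ccccc2)[C@H](OC(=O)c3ccccc3)[C@@]1(Br)CO | intermediate
9 | (3S,4S,7R,8R)-4-acetoxy-8-benzoyloxy-7-[dimethyl(phenyl)silyl]-1-oxaspiro[2.5]oct-5-ene (oxirane O on the top face) | CC(=O)O[C@H]1C=C[C@@H]([Si](C)(C)c2ccccc2)[C@H](OC(=O)c3ccccc3)[C@]14CO4 | intermediate
10 | epoxysilane, the C3–C4 epoxide of 9 with the new oxirane O on the bottom face, anti to Si | CC(=O)O[C@H]1[C@@H]2O[C@@H]2[C@@H]([Si](C)(C)c3ccccc3)[C@H](OC(=O)c4ccccc4)[C@]15CO5 | intermediate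
11 | (3R,4S,7R,8S)-8-acetoxy-4-benzoyloxy-7-hydroxy-1-oxaspiro[2.5]oct-5-ene | CC(=O)O[C@H]1[C@H](O)C=C[C@H](OC(=O)c2ccccc2)[C@]13CO3 | intermediate
12 | (3R,4S,7R,8S)-8-acetoxy-4,7-bis(benzoyloxy)-1-oxaspiro[2.5]oct-5-ene | CC(=O)O[C@H]1[C@H](OC(=O)c2ccccc2)C=C[C@H](OC(=O)c3ccccc3)[C@]14CO4 | intermediate
13 | (1R,2S,3R,6S)-2-acetoxy-3,6-bis(benzoyloxy)-1-[(benzoyloxy)methyl]cyclohex-4-en-1-ol | CC(=O)O[C@H]1[C@H](OC(=O)c2ccccc2)C=C[C@H](OC(=O)c2ccccc2)[C@]1(O)COC(=O)c1ccccc1 | target

**Total step count:** 9. **Longest linear sequence:** 8 (steps 1–3 and 5–9).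

**Steps most likely to fail**

Step 5. The trisubstituted enal may react too slowly with the only moderately electron-rich diene. The endo or facial preference may erode. The Lewis acid may also ionise the allylic acetate/allylsilane array of the product.
The fallback sets out from 6 and replaces the acyclic diene by furan, the diene for which 2-bromoenals have their closest precedent under this class of catalyst (formyl group exo).
- The cycloaddition should give the 7-oxanorbornene bromo aldehyde F1, with the oxygen bridge between C2 and C5, CHO exo, and Br and OBz endo.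
- NaBH4 gives the bromohydrin F2, and DBU closes it with inversion at C1 to the spiro-oxirane F3.
- A rhodium(I)-catalysed anti-SN2' opening of the oxygen bridge with benzoic acid ([Rh(cod)Cl]2, ferrocenyl diphosphine, THF, heat) should place benzoate on C3, trans to the released C2 hydroxyl. The endo benzoate on C6 screens C4, so this should give the ring-opened alcohol F4.
- Ac2O/pyridine then comes back to the route at 12.

Step 7. The peracid may attack the face of silicon, or the acid present may open the C1–O–C7 oxirane.
The fallback sets out from 9.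
- Catalytic OsO4/NMO, a bulkier and neutral oxidant, should add anti to silicon and give the β-hydroxysilane diol F5.
- An acid Peterson elimination (cat. TsOH, THF, 0 °C; C5–Si and C4–OH anti-periplanar) then forms C4=C5, keeps C3–OH and comes back at 11.

Step 9. Attack at the hindered methylene C7 may be sluggish, and acyl groups may migrate at the temperature then needed.
The fallback avoids the oxirane altogether and sets out from 8, isolated in this case.
- BzCl/pyridine gives the bromo benzoate F6.
- Silver(I)-assisted hydrolysis (Ag2CO3, aqueous acetone), in the manner of the second stage of the Woodward cis-hydroxylation, replaces bromine by hydroxyl with inversion. The C2 acetate or the O7 benzoate can both reach the rear of the C1–Br bond, and the acyloxonium ion is opened by water. This gives the tertiary alcohol F7.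
- mCPBA as in step 7 gives, through the epoxysilane F8, the allylic alcohol F9.
- BzCl/pyridine acylates only the secondary C3 hydroxyl and comes back at 13.

**Further compounds**
F1 | step 5 | 7-oxanorbornene bromo aldehyde (CHO exo; Br and OBz endo) | O2[C@H]1C=C[C@@H]2[C@H](OC(=O)c3ccccc3)[C@@]1(Br)C=O
F2 | step 5 | 7-oxanorbornene bromohydrin | O2[C@H]1C=C[C@@H]2[C@H](OC(=O)c3ccccc3)[C@@]1(Br)CO
F3 | step 5 | 7-oxanorbornene spiro-oxirane (oxirane O exo) | O2[C@H]1C=C[C@@H]2[C@H](OC(=O)c3ccccc3)[C@]14CO4
F4 | step 5 | ring-opened alcohol (C2–OH, C3–OBz trans, spiro-oxirane kept) | O[C@H]1[C@H](OC(=O)c2ccccc2)C=C[C@H](OC(=O)c2ccccc2)[C@]13CO3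
F5 | step 7 | β-hydroxysilane diol (C3–OH and C4–OH on the bottom face, anti to Si) | CC(=O)O[C@H]1[C@H](O)[C@H](O)[C@@H]([Si](C)(C)c2ccccc2)[C@H](OC(=O)c3ccccc3)[C@]14CO4
F6 | step 9 | bromo benzoate (O7-benzoate of 8) | CC(=O)O[C@H]1C=C[C@@H]([Si](C)(C)c2ccccc2)[C@H](OC(=O)c3ccccc3)[C@@]1(Br)COC(=O)c1ccccc1
F7 | step 9 | tertiary alcohol (C1–OH on the top face, allylsilane kept) | CC(=O)O[C@H]1C=C[C@@H]([Si](C)(C)c2ccccc2)[C@H](OC(=O)c3ccccc3)[C@]1(O)COC(=O)c1ccccc1
F8 | step 9 | epoxysilane of F7 (oxirane O anti to Si) | CC(=O)O[C@H]1[C@@H]2O[C@@H]2[C@@H]([Si](C)(C)c3ccccc3)[C@H](OC(=O)c4ccccc4)[C@]1(O)COC(=O)c1ccccc1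
F9 | step 9 | allylic alcohol (C3–OH free, C1–OH free) | CC(=O)O[C@H]1[C@H](O)C=C[C@H](OC(=O)c2ccccc2)[C@]1(O)COC(=O)c1ccccc1
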